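In the vessel the substrate stands with free catalyst and meets reagent, and the reckoning here counts how much reagent each flask has seen.

common to all: substrate 0.23 M; free catalyst 0.12 mM

| flask | reagent | temperature | remark | time |
|---|---|---|---|---|
| dawn | 0.39 M (fed, over 30 h) | 85 °C | run made earlier; the fed solution adds 0.25 times the starting volume |  |
| summer | 0.61 M (fed, over 30 h) | 100 °C | run made earlier; the fed solution adds 0.25 times the starting volume |  |
| ash | 0.276 M (fed, over 30 h) | 100 °C | the fed solution adds 0.25 times the starting volume | 30 h |
| elm | 0.276 M | 100 °C | everything together at the start, the whole solution of reagent included, so that from the start the volume is larger by 0.25 times the starting volume | 30 h |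

| run | time / h | target / % | substrate / % |
|---|---|---|---|
| dawn | 5.00 | 2.1 | 99.3 |
| dawn | 10.0 | 0.4 | 97.4 |
| dawn | 15.0 | 4.6 | 95.9 |
| dawn | 20.0 | 6.9 | 93.4 |
| dawn | 25.0 | 8.1 | 89.5 |
| dawn | 30.0 | 9.7 | 86.8 |
| dawn | 40.0 | 14.0 | 84.0 |
| summer | 1.33 | 1.3 | 100.0 |
| summer | 2.00 | 0.5 | 99.7 |
| summer | 3.00 | 0.9 | 98.8 |
| summer | 5.00 | 0.8 | 97.3 |
| summer | 8.00 | 4.4 | 96.1 |
| summer | 12.0 | 8.9 | 90.4 |
| summer | 20.0 | 19.9 | 81.8 |

(readings scatter by 1 percentage point)

- which one finishes higher in amount of target, in percent of the substrate charged ("neither" within 2 percentage points) (ash / elm / neither)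
- amount of target at the end, in percent of the substrate charged, ash
- amount of target at the end, in percent of the substrate charged, elm

- amounts are per litre of the starting volume; all of the dose is in the solution fed

Both fed runs start nearly flat and then steepen, as a rate proportional to [substrate] and [reagent] does while [reagent] climbs from nothing. Call the time integral of [reagent], counted as dosed and diluted with nothing subtracted for use, the exposure; the substrate then falls pseudo-first-order in exposure. The summer run has seen 3.66 M·h by 20.0 h, with 81.8% of its substrate standing, so the exposure constant, the logarithm of substrate lost per unit of exposure, reads 0.0548 M⁻¹ h⁻¹. The dawn run, read at 40.0 h, gives 0.0214 M⁻¹ h⁻¹. Both are readings and carry their scatter.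

Ash and elm share the summer temperature and catalyst, so this reckoning uses the summer constant. Elm holds 0.221 M of reagent from the first moment, and its reckoned target curve leaves at a slope of 0.0121 h⁻¹. Ash's reckoned curve leaves flat, and its [reagent], counted as dosed, reaches that same value as the dose ends. At 15.0 h the exposures give 5.11% for ash and 16.6% for elm. At 30 h ash has seen 3.56 M·h and elm 6.62 M·h, which gives 17.7% and 30.4%. The product of constant and exposure stays below one, at 0.363 for elm, so neither reckoned curve has levelled.

The forecast puts elm ahead, with 18% (14% to 23%) for ash and 30% (22% to 37%) for elm: “Having reagent present from the start wins”.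

The flask gives elm ahead, with 17.3% for ash and 23.6% for elm.

    catalyst intermediate C → free catalyst + target (k = 0.0520 s⁻¹, Ea = 91.0 kJ mol⁻¹)
    substrate + catalyst intermediate B → catalyst intermediate C (k = 10.0 M⁻¹ s⁻¹, Ea = 66.0 kJ mol⁻¹)
    catalyst intermediate A → catalyst intermediate B (k = 0.0420 s⁻¹, Ea = 112 kJ mol⁻¹)
    reagent + free catalyst ⇌ catalyst intermediate A (K = 6.90 M⁻¹, k = 0.0770 M⁻¹ s⁻¹, Ea = 51.0 kJ mol⁻¹, ΔH = 2.00 kJ mol⁻¹)
    reagent ⇌ dormant form (K = 2.10, k = 1.80 × 10⁻⁵ s⁻¹, Ea = 121 kJ mol⁻¹, ΔH = −65.0 kJ mol⁻¹)
    reagent + free catalyst + target → free catalyst + over-reaction product (k = 0.290 M⁻² s⁻¹, Ea = 35.0 kJ mol⁻¹)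
    (constants at 100 °C)

Elm's reckoning stands 6.8 percentage points above the flask, and exposure counts reagent as free. At 5.28 h in elm, reagent passes to the dormant form 3.4 times as fast as it binds free catalyst, forward rates alone. For a repeat of elm at 115 °C, as far above summer as summer stands above dawn, the constant carried on by the same factor reckons at 0.140 M⁻¹ h⁻¹, and on the same 6.62 M·h that leaves 39.6% of the substrate. The computed repeat of elm leaves 46%, with 45.5% target.

Readings and results stem from a simulated flask for an exercise, noise included.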